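**Retrosynthetic overview**

- The last bond made is the ester C(=O)–O bond between the CH2O arm on C2 of the 2H-chromene and (E)-ferulic acid, whose phenol is masked as a TBS ether and freed at the end.
- The strategy rests on C2 of the pyran ring: a fully substituted carbon bearing ring oxygen O1, a methyl group, the CH2O arm and vinylic C3. This is the skeleton of 2-methyl-2-vinyloxirane opened at its tertiary carbon by an aryl oxygen.
- O1–C2 is therefore formed by an enantioconvergent palladium-catalysed allylic etherification of the racemic epoxide with a 2-vinylphenol, and C3=C4 by ring-closing metathesis.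
- Ring order: both benzene rings are bought. The pyran ring is the only ring built, closed by metathesis after the O1–C2 bond exists. The vinylphenol comes from acetovanillone by ortho-iodination and Suzuki vinylation.

Key step: step 3

Assumption: the (S,S) ligand is taken to deliver the R ether by the usual quadrant model of these diamide diphosphines; if the sense of induction proves opposite, the (R,R) ligand is used with no other change.

**Route**

Step 1
Reactants: 1 acetovanillone
Product: 2 5-iodoacetovanillone (1-(4-hydroxy-3-iodo-5-methoxyphenyl)ethanone)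
Conditions: NIS (1.05 equiv), TsOH·H2O (10 mol%), MeCN, 0 °C to rt
Reagents that add atoms: N-iodosuccinimide, O=C1CCC(=O)N1I
Why: Electrophilic aromatic iodination; the phenol directs to its only free ortho position, since the para position carries the acetyl group and the other ortho position the methoxy group, and the deactivating ketone should hold the reaction at mono-iodination.

Step 2
Reactants: 2 5-iodoacetovanillone; 3 vinylboronic acid pinacol ester
Product: 4 1-(4-hydroxy-3-methoxy-5-vinylphenyl)ethanone
Conditions: Pd(dppf)Cl2·CH2Cl2 (3 mol%), K2CO3 (3 equiv), 3 (1.5 equiv), 1,4-dioxane/H2O 4:1, degassed, 80 °C, trace BHT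
Reagents that add atoms: none
Why: Suzuki–Miyaura coupling; zerovalent palladium inserts into the aryl C–I bond, the vinyl group is transferred from boron and reductive elimination gives the styrene, a sequence that tolerates the free phenol and the ketone under aqueous carbonate.

Step 3
Reactants: 4 1-(4-hydroxy-3-methoxy-5-vinylphenyl)ethanone; 5 racemic 2-methyl-2-vinyloxirane
Product: 6 1-{4-[((2R)-1-hydroxy-2-methylbut-3-en-2-yl)oxy]-3-methoxy-5-vinylphenyl}ethanone
Conditions: Pd2(dba)3·CHCl3 (2 mol%), (S,S)-DACH-phenyl Trost ligand N,N'-[(1S,2S)-cyclohexane-1,2-diyl]bis[2-(diphenylphosphanyl)benzamide] (6 mol%), 5 (1.5 equiv), CH2Cl2 (0.05 M), rt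
Reagents that add atoms: none
Why: This is an asymmetric allylic etherification run as a dynamic kinetic asymmetric transformation of a vinyl epoxide: zerovalent palladium opens either enantiomer of 5 to a zwitterionic pi-allyl palladium alkoxide, and the two diastereomeric complexes interconvert by pi-sigma-pi isomerisation faster than they are captured. The alkoxide takes the proton of the acidic phenol 4 (para-acetyl), and the hydrogen-bonded ion pair hands the phenoxide to the neighbouring, fully substituted allyl terminus, which forms the aryl O to C bond and releases the CH2OH arm. No ring is closed in this step; the oxirane is opened. The new quaternary stereocentre is controlled by the chiral pocket of the diphosphine ligand, which selects one face of the equilibrating allyl unit, so both enantiomers of 5 should converge on the R ether. The step needs branched over linear regioselectivity and enantiofacial selectivity; the first is secured by the alkoxide-directed proximal delivery, the second by the ligand together with dilution, which keeps bimolecular capture slower than allyl equilibration. The product alcohol is far less acidic than 4 and both ortho positions of the aryl ether are substituted, so neither a second etherification nor an aromatic Claisen rearrangement should interfere.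

Step 4
Reactants: 6 1-{4-[((2R)-1-hydroxy-2-methylbut-3-en-2-yl)oxy]-3-methoxy-5-vinylphenyl}ethanone
Product: 7 1-[(2R)-2-(hydroxymethyl)-8-methoxy-2-methyl-2H-chromen-6-yl]ethanone
Conditions: second-generation Grubbs catalyst RuCl2(=CHPh)(H2IMes)(PCy3) (3 mol%), CH2Cl2 (0.01 M), 40 °C
Reagents that add atoms: none
Why: Ring-closing metathesis; the ruthenium alkylidene loads on the styrene and cyclises onto the vinyl group at the quaternary carbon, closing the six-membered pyran ring with a necessarily cis C3=C4 bond and losing ethylene, while the stereocentre and the free alcohol are not involved.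

Step 5
Reactants: 8 (E)-ferulic acid
Product: 9 tert-butyldimethylsilyl (E)-3-[4-(tert-butyldimethylsilyloxy)-3-methoxyphenyl]prop-2-enoate
Conditions: TBSCl (2.5 equiv), imidazole (5 equiv), DMF, rt
Reagents that add atoms: tert-butyldimethylsilyl chloride, CC(C)(C)[Si](C)(C)Cl
Why: Imidazole-promoted silylation of both acidic hydroxyl groups (phenol and carboxylic acid), which leaves the E olefin untouched.

Step 6
Reactants: 9 tert-butyldimethylsilyl (E)-3-[4-(tert-butyldimethylsilyloxy)-3-methoxyphenyl]prop-2-enoate
Product: 10 (E)-4-O-TBS-ferulic acid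
Conditions: AcOH/THF/H2O 3:1:1, rt
Reagents that add atoms: none
Why: Selective solvolysis; a silyl ester is far more labile than an aryl silyl ether, so mild aqueous acid should cleave only the acyl O–Si bond and avoid the basic methanolysis that would attack the phenolic silyl ether.

Step 7
Reactants: 7 1-[(2R)-2-(hydroxymethyl)-8-methoxy-2-methyl-2H-chromen-6-yl]ethanone; 10 (E)-4-O-TBS-ferulic acid
Product: 11 [(2R)-6-acetyl-8-methoxy-2-methyl-2H-chromen-2-yl]methyl (E)-3-[4-(tert-butyldimethylsilyloxy)-3-methoxyphenyl]prop-2-enoate
Conditions: 10 (1.3 equiv), DCC (1.4 equiv), DMAP (4-dimethylaminopyridine, 0.3 equiv), CH2Cl2, 0 °C to rt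
Reagents that add atoms: none
Why: Steglich esterification; the carbodiimide activates the acid and DMAP relays the acyl group as an acylpyridinium ion to the primary, neopentyl-type alcohol, while the masked phenol of 10 cannot be acylated and the stereocentre is not touched.

Step 8
Reactants: 11 [(2R)-6-acetyl-8-methoxy-2-methyl-2H-chromen-2-yl]methyl (E)-3-[4-(tert-butyldimethylsilyloxy)-3-methoxyphenyl]prop-2-enoate
Product: 12 CNP0168033.1, [(2R)-6-acetyl-8-methoxy-2-methyl-2H-chromen-2-yl]methyl (E)-3-(4-hydroxy-3-methoxyphenyl)prop-2-enoate
Conditions: TBAF (1.1 equiv), AcOH (1.1 equiv), THF, 0 °C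
Reagents that add atoms: none
Why: Fluoride-induced cleavage of the aryl silyl ether; the acetic acid buffer protonates the phenoxide as it forms, so the cinnamate ester, the methyl ketone and the chromene should not be exposed to base.

**Compound list**

1 | acetovanillone, 1-(4-hydroxy-3-methoxyphenyl)ethanone | CC(=O)c1ccc(O)c(OC)c1 | starting material
2 | 5-iodoacetovanillone, 1-(4-hydroxy-3-iodo-5-methoxyphenyl)ethanone | CC(=O)c1cc(I)c(O)c(OC)c1 | intermediate
3 | vinylboronic acid pinacol ester | C=CB1OC(C)(C)C(C)(C)O1 | starting material
4 | 1-(4-hydroxy-3-methoxy-5-vinylphenyl)ethanone | CC(=O)c1cc(C=C)c(O)c(OC)c1 | intermediate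
5 | racemic 2-methyl-2-vinyloxirane (isoprene monoepoxide) | CC1(C=C)CO1 | starting material
6 | 1-{4-[((2R)-1-hydroxy-2-methylbut-3-en-2-yl)oxy]-3-methoxy-5-vinylphenyl}ethanone | OC[C@@](C)(C=C)Oc1c(C=C)cc(C(C)=O)cc1OC | intermediate
7 | 1-[(2R)-2-(hydroxymethyl)-8-methoxy-2-methyl-2H-chromen-6-yl]ethanone | OC[C@@]1(C)C=Cc2cc(C(C)=O)cc(OC)c2O1 | intermediate
8 | (E)-ferulic acid | COc1cc(/C=C/C(=O)O)ccc1O | starting material
9 | tert-butyldimethylsilyl (E)-3-[4-(tert-butyldimethylsilyloxy)-3-methoxyphenyl]prop-2-enoate | COc1cc(/C=C/C(=O)O[Si](C)(C)C(C)(C)C)ccc1O[Si](C)(C)C(C)(C)C | intermediate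
10 | (E)-4-O-TBS-ferulic acid | COc1cc(/C=C/C(=O)O)ccc1O[Si](C)(C)C(C)(C)C | intermediate
11 | [(2R)-6-acetyl-8-methoxy-2-methyl-2H-chromen-2-yl]methyl (E)-3-[4-(tert-butyldimethylsilyloxy)-3-methoxyphenyl]prop-2-enoate | COc1cc(/C=C/C(=O)OC[C@@]2(C)C=Cc3cc(C(C)=O)cc(OC)c3O2)ccc1O[Si](C)(C)C(C)(C)C | intermediate
12 | CNP0168033.1, [(2R)-6-acetyl-8-methoxy-2-methyl-2H-chromen-2-yl]methyl (E)-3-(4-hydroxy-3-methoxyphenyl)prop-2-enoate | COc1cc(/C=C/C(=O)OC[C@@]2(C)C=Cc3cc(C(C)=O)cc(OC)c3O2)ccc1O | target

**Step count**

Total steps: 8. Longest linear sequence: 6 steps (steps 1, 2, 3, 4, 7, 8); steps 5 and 6 prepare the acid fragment in parallel.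

**Steps most likely to fail**

Step 3. Capture of the pi-allyl intermediate by the doubly ortho-substituted phenoxide at the tertiary terminus may be slow. Attack at the CH2 terminus, re-ionisation of the product (a tertiary allylic ether of an electron-poor phenol) and loss of enantiopurity could then compete. The fallback makes the aryl O to C2 bond and the pyran ring by a propargyl ether rearrangement, sets out from 1 and comes back at 7. Ethynylmagnesium bromide is added to commercial 1-(tert-butyldimethylsilyloxy)propan-2-one in THF to give racemic 1-(tert-butyldimethylsilyloxy)-2-methylbut-3-yn-2-ol F1. This is converted in the flask with trifluoroacetic anhydride and DBU in MeCN into its trifluoroacetate F2, which etherifies 1 under CuCl2·2H2O catalysis to give the aryl 1,1-disubstituted propargyl ether F3. Heating F3 in 1,2-dichlorobenzene at about 180 °C should bring about the propargyl Claisen rearrangement, 1,5-hydrogen shift and 6-pi electrocyclisation at the only free ortho position to give the racemic silyl-protected chromene F4. TBAF in THF then frees the racemic chromenol F5. Preparative chromatography on a chiral stationary phase separates 7 from its S enantiomer F6, which is set aside.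

Step 2. The ortho-iodophenoxide may bind palladium and slow the coupling, and the vinylphenol formed may oligomerise in hot aqueous base. The fallback introduces the vinyl group only after the phenol has been etherified, sets out from 1 and comes back at 6. Bromination of 1 with NBS in MeCN gives 5-bromoacetovanillone F7. The etherification of step 3 is applied to F7 and 5 to give the bromo aryl ether 1-{3-bromo-4-[((2R)-1-hydroxy-2-methylbut-3-en-2-yl)oxy]-5-methoxyphenyl}ethanone F8; the aryl bromide should be inert to the palladium catalyst at room temperature. Suzuki–Miyaura coupling of F8 with 3 (Pd(dppf)Cl2·CH2Cl2, K2CO3, dioxane/H2O, 80 °C) then gives 6 without a free vinylphenol ever being handled.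

Step 7. Acyl transfer to the neopentyl-type alcohol may be slow enough for the O-acylisourea to rearrange to the unreactive N-acylurea. The fallback builds the cinnamate by olefination instead of acylation, sets out from 7 and comes back at 11. Compound 7 is acylated with the small and highly electrophilic 2-(diethoxyphosphoryl)acetyl chloride (from diethylphosphonoacetic acid and oxalyl chloride) and pyridine in CH2Cl2 to give the phosphonoacetate F9. A Horner–Wadsworth–Emmons olefination under Masamune–Roush conditions (LiCl, iPr2NEt, MeCN, rt) with 4-(tert-butyldimethylsilyloxy)-3-methoxybenzaldehyde F10 (from vanillin, TBSCl and imidazole) should then give the E cinnamate 11. The stabilised phosphonate anion should react with the aldehyde much faster than with the aryl methyl ketone.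

**Further compounds**

F1 | step 3 | racemic 1-(tert-butyldimethylsilyloxy)-2-methylbut-3-yn-2-ol | C#CC(C)(O)CO[Si](C)(C)C(C)(C)C
F2 | step 3 | racemic 1-(tert-butyldimethylsilyloxy)-2-methylbut-3-yn-2-yl trifluoroacetate | C#CC(C)(OC(=O)C(F)(F)F)CO[Si](C)(C)C(C)(C)C
F3 | step 3 | racemic 1-{4-[(1-(tert-butyldimethylsilyloxy)-2-methylbut-3-yn-2-yl)oxy]-3-methoxyphenyl}ethanone | CC(=O)c1ccc(OC(C)(C#C)CO[Si](C)(C)C(C)(C)C)c(OC)c1
F4 | step 3 | racemic 1-[2-(tert-butyldimethylsilyloxymethyl)-8-methoxy-2-methyl-2H-chromen-6-yl]ethanone | CC(=O)c1cc2c(c(OC)c1)OC(C)(CO[Si](C)(C)C(C)(C)C)C=C2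
F5 | step 3 | racemic 1-[2-(hydroxymethyl)-8-methoxy-2-methyl-2H-chromen-6-yl]ethanone | CC(=O)c1cc2c(c(OC)c1)OC(C)(CO)C=C2
F6 | step 3 | 1-[(2S)-2-(hydroxymethyl)-8-methoxy-2-methyl-2H-chromen-6-yl]ethanone | OC[C@]1(C)C=Cc2cc(C(C)=O)cc(OC)c2O1
F7 | step 2 | 5-bromoacetovanillone, 1-(3-bromo-4-hydroxy-5-methoxyphenyl)ethanone | CC(=O)c1cc(Br)c(O)c(OC)c1
F8 | step 2 | 1-{3-bromo-4-[((2R)-1-hydroxy-2-methylbut-3-en-2-yl)oxy]-5-methoxyphenyl}ethanone | OC[C@@](C)(C=C)Oc1c(Br)cc(C(C)=O)cc1OC
F9 | step 7 | [(2R)-6-acetyl-8-methoxy-2-methyl-2H-chromen-2-yl]methyl 2-(diethoxyphosphoryl)acetate | CCOP(=O)(CC(=O)OC[C@@]1(C)C=Cc2cc(C(C)=O)cc(OC)c2O1)OCC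
F10 | step 7 | 4-(tert-butyldimethylsilyloxy)-3-methoxybenzaldehyde | COc1cc(C=O)ccc1O[Si](C)(C)C(C)(C)C
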